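**Plan**

- Retrosynthesis: cut the exocyclic C=C at ring C5 (aldol, then dehydration, with an (E)-enal) and the C2–Br/C2=C3 unit (back to a silyl enol ether carrying a sulfinyl group at C3). Then cut two ring bonds of the cyclopentenone at once, C3–C4 and C1–C5 (C1 = C=O, C2 = CBr, C3 = CH, C4 = carbinol carbon, C5 = alkylidene carbon).
- Enabling feature: carbinol C4 is bonded to the enone β-carbon C3 (a like-polarity, homoaldol bond) and C1 is an acyl carbon. With C1 as an acylsilane, enolate addition followed by a 1,2-Brook shift makes C3 nucleophilic, so one methyl ketone acts first as the C5 nucleophile and then as the C4 electrophile.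
- Forward: fragment A (sulfinyl acryloylsilane, 3 steps) and fragment B (enol acetate of the (Z)-octenyl methyl ketone, 3 steps) are joined in a [3+2] annulation that builds the only ring with the ω-chain in place. NBS/elimination then removes the silyl and sulfinyl helpers and installs C2–Br, and the α-chain is attached last.
- Stereochemistry: C4 from the sulfur stereocentre of the sulfinyl helper (chelate-controlled ring closure); side-chain (Z)-alkene from (2Z)-oct-2-en-1-ol; chain (5E)-alkene from E-selective cross-metathesis; exocyclic (7Z)-alkene from a syn-aldol followed by syn-elimination.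

Key step: step 7

Remark: the induction by the sulfinyl group in step 7 is a prediction from a lithium-chelate model; methoxyallene, (2Z)-oct-2-en-1-ol and menthyl 4-methylbenzenesulfinate are taken as commercial.

**Route**

Step 1
Reactants: 1 methoxyallene
Product: 3 tert-butyl(1-methoxypropa-1,2-dien-1-yl)dimethylsilane, via 1-lithio-1-methoxyallene 2 (not isolated)
Conditions: n-BuLi, THF, −78 °C; TBSCl, −78 °C to rt
Reagents that add atoms: tert-butyldimethylsilyl chloride, CC(C)(C)[Si](C)(C)Cl
Why: Alkoxy-directed α-lithiation of the allenyl ether and C-silylation should give the 1-silyl-1-alkoxyallene, a masked acryloylsilane.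

Step 2
Reactants: 3 tert-butyl(1-methoxypropa-1,2-dien-1-yl)dimethylsilane; 4 menthyl 4-methylbenzenesulfinate (of the handedness that delivers 15)
Product: 6 tert-butyl[1-methoxy-3-(4-methylbenzenesulfinyl)propa-1,2-dien-1-yl]dimethylsilane, via lithiated silylallene 5 (not isolated)
Conditions: n-BuLi, THF, −78 °C; then added to 4 in THF (inverse addition), −78 °C; H2O
Reagents that add atoms: none
Why: γ-Lithiation of the silylallene followed by Andersen sulfoxide synthesis (substitution at sulfur with inversion) should transfer the sulfur stereocentre to the sulfoxide; the uncontrolled allene axis is removed in step 3.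

Step 3
Reactants: 6 tert-butyl[1-methoxy-3-(4-methylbenzenesulfinyl)propa-1,2-dien-1-yl]dimethylsilane
Product: 7 (2E)-1-[tert-butyl(dimethyl)silyl]-3-(4-methylbenzenesulfinyl)prop-2-en-1-one
Conditions: 0.5 M aq. H2SO4, THF, 0 °C to rt
Reagents that add atoms: water, O
Why: Hydrolysis of the 1-alkoxyallene (protonation at the central carbon, loss of methanol) should unmask the α,β-unsaturated acylsilane as the conjugated (E)-isomer, and the non-nucleophilic acid leaves the sulfur configuration untouched.

Step 4
Reactants: 8 (2Z)-oct-2-en-1-ol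
Product: 9 (2Z)-1-bromooct-2-ene
Conditions: CBr4, PPh3, CH2Cl2, 0 °C
Reagents that add atoms: carbon tetrabromide, BrC(Br)(Br)Br
Why: Appel bromination of the primary allylic alcohol under neutral conditions should keep the (Z)-geometry.

Step 5
Reactants: 9 (2Z)-1-bromooct-2-ene
Product: 10 (4Z)-undec-4-en-1-yne
Conditions: HC≡CMgBr (3 equiv), CuCl (10 mol %), THF, 0 to 40 °C
Reagents that add atoms: ethynylmagnesium bromide, C#C[Mg]Br
Why: Copper-catalysed coupling of an alkynyl Grignard reagent with a primary allylic bromide (SN2-selective) should give the skipped enyne without touching the (Z)-alkene.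

Step 6
Reactants: 10 (4Z)-undec-4-en-1-yne
Product: 11 (4Z)-undeca-1,4-dien-2-yl acetate
Conditions: AcOH (1.5 equiv), [RuCl2(p-cymene)]2 (1 mol %), P(2-furyl)3 (2 mol %), Na2CO3 (4 mol %), toluene, 50 °C
Reagents that add atoms: acetic acid, CC(=O)O
Why: Ruthenium-catalysed Markovnikov addition of a carboxylic acid to a terminal alkyne should give the 2-acetoxy-1-alkene, a regiodefined source of the methyl-side enolate that deprotonation of the β,γ-unsaturated ketone could not deliver.

Step 7
Reactants: 11 (4Z)-undeca-1,4-dien-2-yl acetate; 7 (2E)-1-[tert-butyl(dimethyl)silyl]-3-(4-methylbenzenesulfinyl)prop-2-en-1-one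
Product: 15 (1S,2R)-4-[(tert-butyldimethylsilyl)oxy]-2-(4-methylbenzenesulfinyl)-1-[(2Z)-oct-2-en-1-yl]cyclopent-3-en-1-ol, via lithium enolate 12 (not isolated), via silyl alkoxide adduct 13 (not isolated), via siloxyallyl lithium 14 (not isolated)
Conditions: 11 (1.2 equiv), MeLi (2.4 equiv), THF, 0 °C; then −80 °C, 7 (1.0 equiv); −80 to −30 °C; AcOH at −78 °C; cold work-up, used at once
Reagents that add atoms: none
Why: Proposed new method: the terminal carbon of lithium enolate 12 adds to the highly electrophilic acylsilane carbonyl of 7 (first C–C bond), the α-silyl alkoxide 13 undergoes a 1,2-Brook shift pulled by formation of the sulfinyl-stabilised siloxyallyl anion 14, and the γ-carbon of this anion adds to the ketone carbonyl (second C–C bond). The closest known reaction type is the Brook rearrangement-mediated [3+2] annulation of β-silyl- and β-phenylthio-acryloylsilanes with lithium enolates of alkyl methyl ketones; the sulfinyl group as stabilising and stereocontrolling substituent and the skipped-ene enolate are the new elements. The cyclopentene ring is closed by 5-exo-trig attack of the allyl anion terminus on the C=O group, the new enol ether double bond being held cis inside the ring. Both new stereocentres arise in this closure: a lithium bridge between sulfinyl oxygen and ketone oxygen, lying exo to the forming ring with the p-tolyl group anti to the forming bond, should place hydroxyl and sulfinyl cis and let the sulfur select the ring face, its handedness chosen to give the (1S,2R)-isomer (C-2 is erased in step 8). The step needs 1,2-addition in preference to conjugate addition, secured by the acylsilane carbonyl at −80 °C, and ring closure faster than proton transfer from the doubly activated CH2 between the C=O and the (Z)-alkene, favoured by the intramolecular five-ring closure in the absence of a proton source.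

Step 8
Reactants: 15 (1S,2R)-4-[(tert-butyldimethylsilyl)oxy]-2-(4-methylbenzenesulfinyl)-1-[(2Z)-oct-2-en-1-yl]cyclopent-3-en-1-ol
Product: 17 (4S)-2-bromo-4-hydroxy-4-[(2Z)-oct-2-en-1-yl]cyclopent-2-en-1-one, via bromo sulfinyl ketone 16 (not isolated)
Conditions: NBS (1.05 equiv), THF, −78 °C; then Et3N, −78 to 0 °C
Reagents that add atoms: N-bromosuccinimide, O=C1CCC(=O)N1Br
Why: Electrophilic bromination of the silyl enol ether is regiospecific for C-3 of 15 (the future C-2 of the enone) and is run cold before the allylic sulfoxide can rearrange, after which the β-sulfinyl ketone should lose sulfenate by E1cB toward the brominated carbon, so both helpers leave while Br and the C2=C3 bond are installed and the carbinol centre is untouched.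

Step 9
Reactants: 17 (4S)-2-bromo-4-hydroxy-4-[(2Z)-oct-2-en-1-yl]cyclopent-2-en-1-one
Product: 18 (4S)-2-bromo-4-[(2Z)-oct-2-en-1-yl]-4-[(triethylsilyl)oxy]cyclopent-2-en-1-one
Conditions: TESOTf, 2,6-lutidine, CH2Cl2, −78 to 0 °C
Reagents that add atoms: triethylsilyl trifluoromethanesulfonate, CC[Si](CC)(CC)OS(=O)(=O)C(F)(F)F
Why: Silyl triflate silylation of the tertiary alcohol removes the acidic OH before the enolate chemistry of step 11.

Step 10
Reactants: 19 methyl hex-5-enoate; 20 (2E)-but-2-enal (crotonaldehyde)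
Product: 21 methyl (5E)-7-oxohept-5-enoate
Conditions: 20 (5 equiv), second-generation Grubbs catalyst (H2IMes)(PCy3)Cl2Ru=CHPh (2.5 mol %), CH2Cl2, 40 °C
Reagents that add atoms: none
Why: Olefin cross-metathesis of a terminal alkene with an enal should give the (E)-enal under thermodynamic control.

Step 11
Reactants: 18 (4S)-2-bromo-4-[(2Z)-oct-2-en-1-yl]-4-[(triethylsilyl)oxy]cyclopent-2-en-1-one; 21 methyl (5E)-7-oxohept-5-enoate
Product: 24 methyl (5E,7S)-7-[(1S,2S)-4-bromo-2-[(2Z)-oct-2-en-1-yl]-5-oxo-2-[(triethylsilyl)oxy]cyclopent-3-en-1-yl]-7-hydroxyhept-5-enoate, via lithium enolate 22 (not isolated), via zirconium enolate 23 (not isolated)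
Conditions: LiN(iPr)2 (LDA), THF, −78 °C; Cp2ZrCl2, −78 to −40 °C; 21, −78 °C; H2O (pH 7)
Reagents that add atoms: none
Why: Kinetic deprotonation at C-5 (the only enolisable position) and transmetalation should give a zirconium enolate whose closed-transition-state aldol addition is expected to be syn-selective whatever the enolate geometry; the enolate face attacked (drawn anti to the silyloxy group) is inconsequential because this ring carbon becomes trigonal in step 12.

Step 12
Reactants: 24 methyl (5E,7S)-7-[(1S,2S)-4-bromo-2-[(2Z)-oct-2-en-1-yl]-5-oxo-2-[(triethylsilyl)oxy]cyclopent-3-en-1-yl]-7-hydroxyhept-5-enoate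
Product: 25 methyl (5E,7Z)-7-[(2R)-4-bromo-2-[(2Z)-oct-2-en-1-yl]-5-oxo-2-[(triethylsilyl)oxy]cyclopent-3-en-1-ylidene]hept-5-enoate
Conditions: DCC (3 equiv), CuCl (20 mol %), toluene, 60 °C
Reagents that add atoms: none
Why: Carbodiimide/CuCl dehydration of a β-hydroxy ketone proceeds by syn-elimination from the O-alkylisourea, which from the syn-aldol should place the chain cis to the ring carbonyl, i.e. the (7Z)-alkene.

Step 13
Reactants: 25 methyl (5E,7Z)-7-[(2R)-4-bromo-2-[(2Z)-oct-2-en-1-yl]-5-oxo-2-[(triethylsilyl)oxy]cyclopent-3-en-1-ylidene]hept-5-enoate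
Product: 26 methyl (5E,7Z)-7-[(2R)-4-bromo-2-hydroxy-2-[(2Z)-oct-2-en-1-yl]-5-oxocyclopent-3-en-1-ylidene]hept-5-enoate
Conditions: HF·pyridine, pyridine, THF, 0 °C
Reagents that add atoms: none
Why: Buffered fluoride cleavage of the tertiary triethylsilyl ether should leave the methyl ester, the vinyl bromide and the cross-conjugated dienone intact.

**Compound list**

1 | methoxyallene (1-methoxypropa-1,2-diene) | COC=C=C | starting material
2 | 1-lithio-1-methoxyallene (formed in the flask) | COC([Li])=C=C | intermediate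
3 | tert-butyl(1-methoxypropa-1,2-dien-1-yl)dimethylsilane | COC(=C=C)[Si](C)(C)C(C)(C)C | intermediate
4 | menthyl 4-methylbenzenesulfinate (crystalline diastereomer, one enantiomer; drawn without its configuration, as is sulfur in 6, 7 and 13–16) | CC(C)C1CCC(C)CC1OS(=O)c1ccc(C)cc1 | starting material
5 | 3-lithio derivative of 3 (formed in the flask) | COC(=C=C[Li])[Si](C)(C)C(C)(C)C | intermediate
6 | tert-butyl[1-methoxy-3-(4-methylbenzenesulfinyl)propa-1,2-dien-1-yl]dimethylsilane (allene axis not controlled) | COC(=C=CS(=O)c1ccc(C)cc1)[Si](C)(C)C(C)(C)C | intermediate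
7 | (2E)-1-[tert-butyl(dimethyl)silyl]-3-(4-methylbenzenesulfinyl)prop-2-en-1-one | CC(C)(C)[Si](C)(C)C(=O)/C=C/S(=O)c1ccc(C)cc1 | intermediate
8 | (2Z)-oct-2-en-1-ol | CCCCC/C=C\CO | starting material
9 | (2Z)-1-bromooct-2-ene | CCCCC/C=C\CBr | intermediate
10 | (4Z)-undec-4-en-1-yne | CCCCC/C=C\CC#C | intermediate
11 | (4Z)-undeca-1,4-dien-2-yl acetate | CCCCC/C=C\CC(=C)OC(C)=O | intermediate
12 | lithium (4Z)-undeca-1,4-dien-2-olate (formed in the flask) | CCCCC/C=C\CC(=C)O[Li] | intermediate
13 | lithium alkoxide from 1,2-addition of 12 to 7 (formed in the flask; new carbinol centre not defined) | CCCCC/C=C\CC(=O)CC(O[Li])(/C=C/S(=O)c1ccc(C)cc1)[Si](C)(C)C(C)(C)C | intermediate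
14 | Brook-rearranged siloxyallyl lithium (formed in the flask) | CCCCC/C=C\CC(=O)C/C(O[Si](C)(C)C(C)(C)C)=C\C([Li])S(=O)c1ccc(C)cc1 | intermediate
15 | (1S,2R)-4-[(tert-butyldimethylsilyl)oxy]-2-(4-methylbenzenesulfinyl)-1-[(2Z)-oct-2-en-1-yl]cyclopent-3-en-1-ol | CCCCC/C=C\C[C@]1(O)CC(O[Si](C)(C)C(C)(C)C)=C[C@H]1S(=O)c1ccc(C)cc1 | intermediate
16 | 2-bromo-4-hydroxy-3-(4-methylbenzenesulfinyl)-4-[(2Z)-oct-2-en-1-yl]cyclopentan-1-one (formed in the flask; C-3, C-4 and sulfur as in 15, C-2 epimers) | CCCCC/C=C\C[C@]1(O)CC(=O)C(Br)[C@H]1S(=O)c1ccc(C)cc1 | intermediate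
17 | (4S)-2-bromo-4-hydroxy-4-[(2Z)-oct-2-en-1-yl]cyclopent-2-en-1-one | CCCCC/C=C\C[C@@]1(O)C=C(Br)C(=O)C1 | intermediate
18 | (4S)-2-bromo-4-[(2Z)-oct-2-en-1-yl]-4-[(triethylsilyl)oxy]cyclopent-2-en-1-one | CCCCC/C=C\C[C@@]1(O[Si](CC)(CC)CC)C=C(Br)C(=O)C1 | intermediate
19 | methyl hex-5-enoate | COC(=O)CCCC=C | starting material
20 | (2E)-but-2-enal (crotonaldehyde) | C/C=C/C=O | starting material
21 | methyl (5E)-7-oxohept-5-enoate | COC(=O)CCC/C=C/C=O | intermediate
22 | lithium enolate of 18 (formed in the flask) | CCCCC/C=C\C[C@@]1(O[Si](CC)(CC)CC)C=C(Br)C(O[Li])=C1 | intermediate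
23 | chlorobis(cyclopentadienyl)zirconium enolate of 18 (formed in the flask) | CCCCC/C=C\C[C@@]1(O[Si](CC)(CC)CC)C=C(Br)C(O[Zr](Cl)(C2C=CC=C2)C3C=CC=C3)=C1 | intermediate
24 | methyl (5E,7S)-7-[(1S,2S)-4-bromo-2-[(2Z)-oct-2-en-1-yl]-5-oxo-2-[(triethylsilyl)oxy]cyclopent-3-en-1-yl]-7-hydroxyhept-5-enoate (syn-aldol) | CCCCC/C=C\C[C@@]1(O[Si](CC)(CC)CC)C=C(Br)C(=O)[C@H]1[C@@H](O)/C=C/CCCC(=O)OC | intermediate
25 | methyl (5E,7Z)-7-[(2R)-4-bromo-2-[(2Z)-oct-2-en-1-yl]-5-oxo-2-[(triethylsilyl)oxy]cyclopent-3-en-1-ylidene]hept-5-enoate | CCCCC/C=C\C[C@@]1(O[Si](CC)(CC)CC)C=C(Br)C(=O)/C1=C\C=C\CCCC(=O)OC | intermediate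
26 | methyl (5E,7Z)-7-[(2R)-4-bromo-2-hydroxy-2-[(2Z)-oct-2-en-1-yl]-5-oxocyclopent-3-en-1-ylidene]hept-5-enoate | CCCCC/C=C\C[C@@]1(O)C=C(Br)C(=O)/C1=C\C=C\CCCC(=O)OC | target

**Step count and risks**

Total steps: 13. Longest linear sequence: 9 steps (1, 2, 3, 7, 8, 9, 11, 12, 13 from methoxyallene; equally 4, 5, 6, 7, 8, 9, 11, 12, 13 from (2Z)-oct-2-en-1-ol).

Steps most likely to fail:

1. Step 7 (Proposed new method). What may go wrong:
   - conjugate addition of the enolate to the sulfinyl enone instead of 1,2-addition;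
   - quenching of the allyl anion by proton transfer from the doubly activated CH2 before ring closure;
   - low facial selectivity from the sulfinyl group.

   Fallback (known chemistry), setting out from 3 and commercial 4,4-dimethoxybutan-2-one and rejoining at 18: lithiation of 3 and quench with diphenyl disulfide gives thioallene F1, hydrolysed (aq. H2SO4) to the phenylthio acryloylsilane F2. The precedented annulation of F2 with the LiN(iPr)2-derived enolate of 4,4-dimethoxybutan-2-one (a simple alkyl methyl ketone) gives racemic cyclopentenol F3. TBAF/AcOH then Et3N gives enone F4, and Br2 followed by Et3N (no other alkene present) gives bromoenone F5. F5 is resolved by preparative chromatography on a chiral stationary phase to F6. Silylation (TESOTf, 2,6-lutidine) gives F7, aqueous trifluoroacetic acid unmasks aldehyde F8, and a Z-selective Wittig reaction with hexylidenetriphenylphosphorane (from hexyltriphenylphosphonium bromide and NaN(SiMe3)2, −78 °C) rejoins the route at 18.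

2. Step 12 (with step 11). What may go wrong: erosion of syn-selectivity in the aldol, or competing E1cB elimination that scrambles the alkene geometry.

   Fallback, setting out from 24 and rejoining at 25: mesylation (MsCl, Et3N) gives methanesulfonate F9, and base-induced elimination (DBU) gives 25 together with its (7E)-isomer F10. The isomers are separated by chromatography and F10 is re-equilibrated at the exocyclic double bond (catalytic I2, light) and recycled, so geometry is handled by separation and equilibration instead of by stereospecific elimination.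

3. Step 8. What may go wrong: [2,3]-sigmatropic rearrangement of the allylic sulfoxide before bromination, or loss of the sulfinyl group without bromine incorporation.

   Fallback, setting out from 15 and rejoining at 17: TBAF/AcOH then Et3N cleaves the silyl enol ether and expels sulfenate to give enone F11. Nucleophilic epoxidation (t-BuOOH, benzyltrimethylammonium hydroxide) of the electron-poor ring double bond, which leaves the (Z)-alkene of the side chain alone, gives epoxy ketone F12. LiBr/AcOH opens the epoxide at C-2 to bromohydrin F13, and MsCl/Et3N dehydration gives 17.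

**Further compounds**

F1 | step 7 | tert-butyl[1-methoxy-3-(phenylsulfanyl)propa-1,2-dien-1-yl]dimethylsilane | COC(=C=CSc1ccccc1)[Si](C)(C)C(C)(C)C
F2 | step 7 | (2E)-1-[tert-butyl(dimethyl)silyl]-3-(phenylsulfanyl)prop-2-en-1-one | CC(C)(C)[Si](C)(C)C(=O)/C=C/Sc1ccccc1
F3 | step 7 | racemic 4-[(tert-butyldimethylsilyl)oxy]-1-(2,2-dimethoxyethyl)-2-(phenylsulfanyl)cyclopent-3-en-1-ol | COC(CC1(O)CC(O[Si](C)(C)C(C)(C)C)=CC1Sc1ccccc1)OC
F4 | step 7 | racemic 4-(2,2-dimethoxyethyl)-4-hydroxycyclopent-2-en-1-one | COC(CC1(O)CC(=O)C=C1)OC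
F5 | step 7 | racemic 2-bromo-4-(2,2-dimethoxyethyl)-4-hydroxycyclopent-2-en-1-one | COC(CC1(O)CC(=O)C(Br)=C1)OC
F6 | step 7 | (4S)-2-bromo-4-(2,2-dimethoxyethyl)-4-hydroxycyclopent-2-en-1-one | COC(C[C@@]1(O)C=C(Br)C(=O)C1)OC
F7 | step 7 | (4S)-2-bromo-4-(2,2-dimethoxyethyl)-4-[(triethylsilyl)oxy]cyclopent-2-en-1-one | COC(C[C@@]1(O[Si](CC)(CC)CC)C=C(Br)C(=O)C1)OC
F8 | step 7 | 2-[(1S)-3-bromo-4-oxo-1-[(triethylsilyl)oxy]cyclopent-2-en-1-yl]acetaldehyde | O=CC[C@@]1(O[Si](CC)(CC)CC)C=C(Br)C(=O)C1
F9 | step 12 | 7-O-methanesulfonate of 24 | CCCCC/C=C\C[C@@]1(O[Si](CC)(CC)CC)C=C(Br)C(=O)[C@H]1[C@@H](OS(C)(=O)=O)/C=C/CCCC(=O)OC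
F10 | step 12 | (7E)-isomer of 25 | CCCCC/C=C\C[C@@]1(O[Si](CC)(CC)CC)C=C(Br)C(=O)/C1=C/C=C/CCCC(=O)OC
F11 | step 8 | (4S)-4-hydroxy-4-[(2Z)-oct-2-en-1-yl]cyclopent-2-en-1-one | CCCCC/C=C\C[C@@]1(O)C=CC(=O)C1
F12 | step 8 | 2,3-epoxide of F11 (epoxide face not defined) | CCCCC/C=C\C[C@@]1(O)C2OC2C(=O)C1
F13 | step 8 | (4S)-2-bromo-3,4-dihydroxy-4-[(2Z)-oct-2-en-1-yl]cyclopentan-1-one | CCCCC/C=C\C[C@@]1(O)C(O)C(Br)C(=O)C1
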